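**Retrosynthetic overview**

- The target is a trans-2,3-diaryl-2,3-dihydrobenzofuran. The last operations strip all O-alkyl groups and, before that, attach ring B (the 3,5-dioxygenated phenyl) to C3 by decarboxylative arylation of a C3 carboxylic acid, trans to the C2 aryl group.
- The strategy rests on this feature: C2 is at once bonded to O1 and benzylic to the 4-oxygenated phenyl ring A, and ring C (the benzo ring) carries oxygen on both carbons flanking C3a (O1 on C7a, the phenol oxygen on C4). A carbene at C3 flanked by two identical 4-methoxybenzyl (PMB) ethers therefore gives the same dihydrofuran from either CH2.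
- The only ring formed is the dihydrofuran ring (O1–C2–C3–C3a–C7a), closed through the C2–C3 bond by enantioselective rhodium-carbene C–H insertion; all benzene rings are bought.
- The diazoester comes from an aryl glyoxylate (tosylhydrazone, then base). The glyoxylate comes from lithiation of a resorcinol bis-MOM ether between its two oxygens, followed by MOM-to-PMB exchange.
- The bibenzyl arm comes from a Horner–Wadsworth–Emmons olefination of protected 3,5-dihydroxybenzaldehyde and hydrogenation.

Key step: step 9

**Assumption (remark on the chemistry):** phthaloyl-tert-leucinate dirhodium catalysts made from the (S)-amino acid are taken to give the (2R,3S) cis ester in insertions of 2-(benzyloxy)aryl diazoacetates. The mirror-image catalyst Rh2(R-PTTL)4, dirhodium tetrakis[N-phthaloyl-(R)-tert-leucinate], is therefore written for the (2S,3R) ester 14. The sense is to be confirmed on the first run (for example by X-ray analysis of a heavy-atom amide of acid 16), and the other catalyst enantiomer is used if the di-ortho-substituted substrate responds the opposite way.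

**Route**

Step 1
Reactants: 1 3,5-dihydroxybenzaldehyde
Product: 2 3,5-bis(methoxymethoxy)benzaldehyde
Conditions: MOMCl (2.5 equiv), iPr2NEt, CH2Cl2, 0 °C to rt
Reagents that add atoms: chloromethyl methyl ether, COCCl
Why: Base-mediated O-alkylation of both phenols (MOM ether formation) should proceed cleanly and leaves the aldehyde untouched.

Step 2
Reactants: 2 3,5-bis(methoxymethoxy)benzaldehyde; 3 diethyl (4-methoxybenzyl)phosphonate
Product: 4 (E)-1,3-bis(methoxymethoxy)-5-[2-(4-methoxyphenyl)ethenyl]benzene
Conditions: KOtBu, THF, 0 °C to rt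
Reagents that add atoms: none
Why: Horner–Wadsworth–Emmons olefination of an aryl aldehyde with a benzylic phosphonate anion should give the E-stilbene; the alkene geometry is of no consequence because it is hydrogenated next.

Step 3
Reactants: 4 (E)-1,3-bis(methoxymethoxy)-5-[2-(4-methoxyphenyl)ethenyl]benzene
Product: 5 1,3-bis(methoxymethoxy)-5-[2-(4-methoxyphenyl)ethyl]benzene
Conditions: H2 (1 atm), Pd/C, EtOAc, rt
Reagents that add atoms: none
Why: Catalytic hydrogenation of the stilbene double bond is reliable, and MOM and methyl ethers are inert to it (no benzyl-type ether is present yet).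

Step 4
Reactants: 5 1,3-bis(methoxymethoxy)-5-[2-(4-methoxyphenyl)ethyl]benzene; 6 methyl chlorooxoacetate
Product: 8 methyl 2-{2,6-bis(methoxymethoxy)-4-[2-(4-methoxyphenyl)ethyl]phenyl}-2-oxoacetate, via aryllithium 7 (not isolated)
Conditions: n-BuLi, THF, 0 °C, 1 h; then cannulation into ClCOCO2Me (2 equiv), THF, −78 °C
Reagents that add atoms: none
Why: Directed ortho-metalation removes the proton between the two chelating MOM-oxy groups (the most acidic site), and inverse addition of the hindered aryllithium to the acid chloride at low temperature should stop at the α-keto ester (acylation of an organolithium).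

Step 5
Reactants: 8 methyl 2-{2,6-bis(methoxymethoxy)-4-[2-(4-methoxyphenyl)ethyl]phenyl}-2-oxoacetate
Product: 9 methyl 2-{2,6-dihydroxy-4-[2-(4-methoxyphenyl)ethyl]phenyl}-2-oxoacetate
Conditions: HCl (from AcCl), MeOH, 40 °C; crude product used directly
Reagents that add atoms: none
Why: Acid-catalysed acetal exchange cleaves both MOM ethers, and methanol as solvent keeps the glyoxylate as its methyl ester rather than letting it lactonise onto the ortho phenol.

Step 6
Reactants: 9 methyl 2-{2,6-dihydroxy-4-[2-(4-methoxyphenyl)ethyl]phenyl}-2-oxoacetate; 10 4-methoxybenzyl chloride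
Product: 11 methyl 2-{2,6-bis[(4-methoxybenzyl)oxy]-4-[2-(4-methoxyphenyl)ethyl]phenyl}-2-oxoacetate
Conditions: 10 (2.4 equiv in all), K2CO3 (3 equiv), KI (cat.), DMF, 60 °C
Reagents that add atoms: 4-methoxybenzyl chloride (the second equivalent of 10), COc1ccc(CCl)cc1
Why: Williamson etherification is standard for 2,6-dihydroxyaryl ketones and consumes two equivalents of 10, one for each hydrogen-bonded phenol, while the keto ester has no enolisable proton to interfere.

Step 7
Reactants: 11 methyl 2-{2,6-bis[(4-methoxybenzyl)oxy]-4-[2-(4-methoxyphenyl)ethyl]phenyl}-2-oxoacetate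
Product: 12 methyl 2-{2,6-bis[(4-methoxybenzyl)oxy]-4-[2-(4-methoxyphenyl)ethyl]phenyl}-2-[2-(4-methylbenzenesulfonyl)hydrazinylidene]acetate (tosylhydrazone, C=N geometry not defined)
Conditions: TsNHNH2, PPTS (cat.), toluene, 80 °C
Reagents that add atoms: 4-methylbenzenesulfonohydrazide, Cc1ccc(cc1)S(=O)(=O)NN
Why: Condensation of the activated α-keto ester carbonyl with tosylhydrazide (hydrazone formation) should proceed despite the two ortho substituents, and the mild acid catalyst spares the PMB ethers.

Step 8
Reactants: 12 the tosylhydrazone of step 7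
Product: 13 methyl 2-{2,6-bis[(4-methoxybenzyl)oxy]-4-[2-(4-methoxyphenyl)ethyl]phenyl}-2-diazoacetate
Conditions: DBU, CH2Cl2, rt, dark
Reagents that add atoms: none
Why: Bamford–Stevens-type base-induced loss of sulfinate from a glyoxylate tosylhydrazone gives the ester-stabilised aryl diazo compound at room temperature, and it avoids the diazo transfer that is sluggish for di-ortho-substituted arylacetates.

Step 9
Reactants: 13 methyl 2-{2,6-bis[(4-methoxybenzyl)oxy]-4-[2-(4-methoxyphenyl)ethyl]phenyl}-2-diazoacetate
Product: 14 methyl (2S,3R)-4-[(4-methoxybenzyl)oxy]-2-(4-methoxyphenyl)-6-[2-(4-methoxyphenyl)ethyl]-2,3-dihydro-1-benzofuran-3-carboxylate (cis)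
Conditions: Rh2(R-PTTL)4 (1 mol %), toluene, slow addition of 13, −78 °C to −40 °C
Reagents that add atoms: none
Why: The divalent rhodium dimer expels N2 from 13 to give an electrophilic carbene at the future C3, which inserts into a benzylic C–H bond of one PMB ether five atoms away through a concerted, asynchronous three-centre transition state with hydride-transfer character, forming C2–C3. The closest known reaction type is the dirhodium-carboxylate-catalysed enantioselective intramolecular 1,5-C–H insertion of methyl 2-(benzyloxy)aryl diazoacetates to cis-2-aryl-2,3-dihydrobenzofuran-3-carboxylates; the second ortho substituent on the carbene-bearing ring is the untested element. The dihydrofuran ring (O1–C2–C3–C3a–C7a) closes as a five-membered ring by this 1,5-insertion, the only activated C–H bond within reach. C2 is set by the chiral phthalimido-tert-leucinate ligand sphere, which selects one of the two enantiotopic benzylic hydrogens, and C3 is set cis to the C2 aryl group by the geometry of the concerted insertion; the C3 configuration is not needed later. The step needs enantioselection at C2 and chemoselectivity over carbene dimerisation and addition to an arene; the C–H bond doubly activated by O1 and the 4-methoxyphenyl ring, low temperature and slow addition should secure these. Site selectivity is no issue because the two PMB ethers flank the carbene carbon symmetrically and give the same product, the unused one remaining as protection for the C4 oxygen.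

Step 10
Reactants: 14 the cis ester of step 9
Product: 16 (2S,3S)-4-[(4-methoxybenzyl)oxy]-2-(4-methoxyphenyl)-6-[2-(4-methoxyphenyl)ethyl]-2,3-dihydro-1-benzofuran-3-carboxylic acid (trans), via trans methyl ester 15 (not isolated)
Conditions: NaOMe (cat.), MeOH/THF, rt; then LiOH, H2O, 50 °C; cold 1 M HCl to pH 3
Reagents that add atoms: lithium hydroxide, [Li+].[OH-]
Why: Enolate-mediated epimerisation at C3 to the more stable trans ester followed by saponification should give one acid; C2 should stay intact because ring opening by β-elimination of the phenoxide from the enolate is a disfavoured 5-endo process.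

Step 11
Reactants: 16 the trans acid of step 10
Product: 17 1,3-dioxo-1,3-dihydro-2H-isoindol-2-yl (2S,3S)-4-[(4-methoxybenzyl)oxy]-2-(4-methoxyphenyl)-6-[2-(4-methoxyphenyl)ethyl]-2,3-dihydro-1-benzofuran-3-carboxylate
Conditions: N-hydroxyphthalimide, DIC, DMAP (cat.), CH2Cl2, rt
Reagents that add atoms: N-hydroxyphthalimide, O=C1c2ccccc2C(=O)N1O
Why: Carbodiimide (Steglich-type) esterification gives the redox-active ester; any epimerisation at C3 is irrelevant because this centre becomes a radical in step 13.

Step 12
Reactants: 18 1-bromo-3,5-dimethoxybenzene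
Product: 20 (3,5-dimethoxyphenyl)zinc chloride (THF solution, LiCl complex), via arylmagnesium bromide 19 (not isolated)
Conditions: Mg, LiCl, THF, rt; then ZnCl2, THF, 0 °C to rt
Reagents that add atoms: zinc chloride, Cl[Zn]Cl
Why: LiCl-assisted Grignard formation followed by transmetalation to zinc gives the mild arylzinc nucleophile needed for the coupling.

Step 13
Reactants: 17 the N-hydroxyphthalimide ester of step 11; 20 (3,5-dimethoxyphenyl)zinc chloride
Product: 21 (2S,3S)-3-(3,5-dimethoxyphenyl)-4-[(4-methoxybenzyl)oxy]-2-(4-methoxyphenyl)-6-[2-(4-methoxyphenyl)ethyl]-2,3-dihydro-1-benzofuran (trans)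
Conditions: NiCl2(dme) (20 mol %), 4,4'-di-tert-butyl-2,2'-bipyridine (40 mol %), THF/DMF, rt
Reagents that add atoms: none
Why: Nickel-catalysed decarboxylative Negishi-type arylation of a redox-active ester: single-electron reduction releases CO2 and phthalimide anion, and the planar benzylic C3 radical should be captured by the aryl–nickel species on the face opposite the C2 aryl group, so that reductive elimination gives the trans product with C2 unchanged.

Step 14
Reactants: 21 the protected trans compound of step 13
Product: 22 5-{(2S,3S)-4-hydroxy-2-(4-hydroxyphenyl)-6-[2-(4-hydroxyphenyl)ethyl]-2,3-dihydro-1-benzofuran-3-yl}benzene-1,3-diol (target)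
Conditions: BBr3 (12 equiv), pentamethylbenzene (5 equiv), CH2Cl2, −78 °C to rt; MeOH, then aq. NaHCO3
Reagents that add atoms: none
Why: Lewis-acid ether cleavage by BBr3 removes the four methyl ethers and the PMB ether in one operation, with pentamethylbenzene as a non-basic scavenger that traps the 4-methoxybenzyl cation by Friedel–Crafts alkylation before it can attack the electron-rich rings; the trans arrangement is the thermodynamic one and should persist.

**Compound list**

1 | 3,5-dihydroxybenzaldehyde | O=Cc1cc(O)cc(O)c1 | starting material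
2 | 3,5-bis(methoxymethoxy)benzaldehyde | COCOc1cc(C=O)cc(OCOC)c1 | intermediate
3 | diethyl (4-methoxybenzyl)phosphonate | CCOP(=O)(Cc1ccc(OC)cc1)OCC | starting material
4 | (E)-1,3-bis(methoxymethoxy)-5-[2-(4-methoxyphenyl)ethenyl]benzene | COCOc1cc(/C=C/c2ccc(OC)cc2)cc(OCOC)c1 | intermediate
5 | 1,3-bis(methoxymethoxy)-5-[2-(4-methoxyphenyl)ethyl]benzene | COCOc1cc(CCc2ccc(OC)cc2)cc(OCOC)c1 | intermediate
6 | methyl chlorooxoacetate | COC(=O)C(=O)Cl | starting material
7 | {2,6-bis(methoxymethoxy)-4-[2-(4-methoxyphenyl)ethyl]phenyl}lithium | [Li]c1c(OCOC)cc(CCc2ccc(OC)cc2)cc1OCOC | intermediate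
8 | methyl 2-{2,6-bis(methoxymethoxy)-4-[2-(4-methoxyphenyl)ethyl]phenyl}-2-oxoacetate | COC(=O)C(=O)c1c(OCOC)cc(CCc2ccc(OC)cc2)cc1OCOC | intermediate
9 | methyl 2-{2,6-dihydroxy-4-[2-(4-methoxyphenyl)ethyl]phenyl}-2-oxoacetate | COC(=O)C(=O)c1c(O)cc(CCc2ccc(OC)cc2)cc1O | intermediate
10 | 4-methoxybenzyl chloride | COc1ccc(CCl)cc1 | starting material
11 | methyl 2-{2,6-bis[(4-methoxybenzyl)oxy]-4-[2-(4-methoxyphenyl)ethyl]phenyl}-2-oxoacetate | COC(=O)C(=O)c1c(OCc2ccc(OC)cc2)cc(CCc2ccc(OC)cc2)cc1OCc1ccc(OC)cc1 | intermediate
12 | methyl 2-{2,6-bis[(4-methoxybenzyl)oxy]-4-[2-(4-methoxyphenyl)ethyl]phenyl}-2-[2-(4-methylbenzenesulfonyl)hydrazinylidene]acetate | COC(=O)C(=NNS(=O)(=O)c1ccc(C)cc1)c1c(OCc2ccc(OC)cc2)cc(CCc2ccc(OC)cc2)cc1OCc1ccc(OC)cc1 | intermediate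
13 | methyl 2-{2,6-bis[(4-methoxybenzyl)oxy]-4-[2-(4-methoxyphenyl)ethyl]phenyl}-2-diazoacetate | COC(=O)C(=[N+]=[N-])c1c(OCc2ccc(OC)cc2)cc(CCc2ccc(OC)cc2)cc1OCc1ccc(OC)cc1 | intermediate
14 | methyl (2S,3R)-4-[(4-methoxybenzyl)oxy]-2-(4-methoxyphenyl)-6-[2-(4-methoxyphenyl)ethyl]-2,3-dihydro-1-benzofuran-3-carboxylate (cis) | COc1ccc(CCc2cc(OCc4ccc(OC)cc4)c3c(c2)O[C@H](c2ccc(OC)cc2)[C@@H]3C(=O)OC)cc1 | intermediate
15 | methyl (2S,3S)-4-[(4-methoxybenzyl)oxy]-2-(4-methoxyphenyl)-6-[2-(4-methoxyphenyl)ethyl]-2,3-dihydro-1-benzofuran-3-carboxylate (trans) | COc1ccc(CCc2cc(OCc4ccc(OC)cc4)c3c(c2)O[C@H](c2ccc(OC)cc2)[C@H]3C(=O)OC)cc1 | intermediate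
16 | (2S,3S)-4-[(4-methoxybenzyl)oxy]-2-(4-methoxyphenyl)-6-[2-(4-methoxyphenyl)ethyl]-2,3-dihydro-1-benzofuran-3-carboxylic acid (trans) | COc1ccc(CCc2cc(OCc4ccc(OC)cc4)c3c(c2)O[C@H](c2ccc(OC)cc2)[C@H]3C(=O)O)cc1 | intermediate
17 | 1,3-dioxo-1,3-dihydro-2H-isoindol-2-yl (2S,3S)-4-[(4-methoxybenzyl)oxy]-2-(4-methoxyphenyl)-6-[2-(4-methoxyphenyl)ethyl]-2,3-dihydro-1-benzofuran-3-carboxylate | COc1ccc(CCc2cc(OCc4ccc(OC)cc4)c3c(c2)O[C@H](c2ccc(OC)cc2)[C@H]3C(=O)ON2C(=O)c4ccccc4C2=O)cc1 | intermediate
18 | 1-bromo-3,5-dimethoxybenzene | COc1cc(Br)cc(OC)c1 | starting material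
19 | (3,5-dimethoxyphenyl)magnesium bromide | COc1cc(OC)cc([Mg]Br)c1 | intermediate
20 | (3,5-dimethoxyphenyl)zinc chloride | COc1cc(OC)cc([Zn]Cl)c1 | intermediate
21 | (2S,3S)-3-(3,5-dimethoxyphenyl)-4-[(4-methoxybenzyl)oxy]-2-(4-methoxyphenyl)-6-[2-(4-methoxyphenyl)ethyl]-2,3-dihydro-1-benzofuran | COc1ccc(CCc2cc(OCc4ccc(OC)cc4)c3c(c2)O[C@H](c2ccc(OC)cc2)[C@H]3c2cc(OC)cc(OC)c2)cc1 | intermediate
22 | 5-{(2S,3S)-4-hydroxy-2-(4-hydroxyphenyl)-6-[2-(4-hydroxyphenyl)ethyl]-2,3-dihydro-1-benzofuran-3-yl}benzene-1,3-diol | Oc1ccc(CCc2cc(O)c3c(c2)O[C@H](c2ccc(O)cc2)[C@H]3c2cc(O)cc(O)c2)cc1 | target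

**Step count**

Total: 14 steps. Longest linear sequence: 13 steps (steps 1 to 11, 13 and 14); step 12 is a one-step side branch.

**Steps most likely to fail**

1. Step 9 (C–H insertion). The two ortho substituents twist the carbene out of the aryl plane, which may slow the insertion, let carbene dimerisation or addition to an anisyl ring compete, or erode the discrimination between the two benzylic hydrogens. Fallback: setting out from 13, decomposition with the achiral catalyst Rh2(OAc)4 (CH2Cl2, rt) should give the racemic cis/trans methyl ester F1. Treatment as in step 10 (NaOMe, then LiOH) converts it into the racemic trans acid F2. Classical resolution by crystallisation with 1-phenylethylamine gives the 1-phenylethylammonium salt of the (2S,3S)-acid F3; the enantiomer of the amine is chosen so that this salt is the less soluble one. Acidification of the salt returns the route at 16.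

2. Step 13 (decarboxylative arylation). The benzylic C3 radical may dimerise or be reduced instead of being captured by nickel, the arylzinc may attack or deprotonate the activated ester, and facial selectivity at C3 may be incomplete. Any cis isomer has to be removed by chromatography before step 14, since acid-mediated C2–O ionisation there would turn it into the enantiomer of the target. Fallback: setting out from acid 16 (without 17 and 20), metallaphotoredox decarboxylative arylation with aryl bromide 18 (Ir[dF(CF3)ppy]2(dtbbpy)PF6, NiCl2(dme), 4,4'-di-tert-butyl-2,2'-bipyridine, Cs2CO3, DMF, blue light, rt) generates the same C3 radical oxidatively from the carboxylate and needs no organozinc reagent; it returns the route at 21.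

3. Step 14 (global dealkylation). The 4-methoxybenzyl cation released next to resorcinol-type rings may alkylate them despite the scavenger, and cleavage of five ethers may stop short. Fallback: setting out from 21, the PMB ether is first removed reductively by hydrogenolysis (H2, Pd/C, EtOAc/MeOH, rt, stopped as soon as the primary aryl PMB ether is consumed so that the slower-reacting secondary ring C2–O1 bond is spared), which generates no benzyl cation and should give (2S,3S)-3-(3,5-dimethoxyphenyl)-2-(4-methoxyphenyl)-6-[2-(4-methoxyphenyl)ethyl]-2,3-dihydro-1-benzofuran-4-ol F4. BBr3 (CH2Cl2, −78 °C to rt) then cleaves only the four methyl ethers and returns the route at 22.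

**Further compounds**

F1 | step 9 | methyl 4-[(4-methoxybenzyl)oxy]-2-(4-methoxyphenyl)-6-[2-(4-methoxyphenyl)ethyl]-2,3-dihydro-1-benzofuran-3-carboxylate, racemic cis/trans mixture | COc1ccc(CCc2cc(OCc4ccc(OC)cc4)c3c(c2)OC(c2ccc(OC)cc2)C3C(=O)OC)cc1
F2 | step 9 | racemic trans-4-[(4-methoxybenzyl)oxy]-2-(4-methoxyphenyl)-6-[2-(4-methoxyphenyl)ethyl]-2,3-dihydro-1-benzofuran-3-carboxylic acid (both enantiomers) | COc1ccc(CCc2cc(OCc4ccc(OC)cc4)c3c(c2)O[C@H](c2ccc(OC)cc2)[C@H]3C(=O)O)cc1.COc1ccc(CCc2cc(OCc4ccc(OC)cc4)c3c(c2)O[C@@H](c2ccc(OC)cc2)[C@@H]3C(=O)O)cc1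
F3 | step 9 | 1-phenylethylammonium (2S,3S)-4-[(4-methoxybenzyl)oxy]-2-(4-methoxyphenyl)-6-[2-(4-methoxyphenyl)ethyl]-2,3-dihydro-1-benzofuran-3-carboxylate (configuration of the amine not encoded in the SMILES) | COc1ccc(CCc2cc(OCc4ccc(OC)cc4)c3c(c2)O[C@H](c2ccc(OC)cc2)[C@H]3C(=O)[O-])cc1.CC([NH3+])c1ccccc1
F0 | step 13 | none | none
F4 | step 14 | (2S,3S)-3-(3,5-dimethoxyphenyl)-2-(4-methoxyphenyl)-6-[2-(4-methoxyphenyl)ethyl]-2,3-dihydro-1-benzofuran-4-ol | COc1ccc(CCc2cc(O)c3c(c2)O[C@H](c2ccc(OC)cc2)[C@H]3c2cc(OC)cc(OC)c2)cc1
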